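## Retrosynthetic overview

- Target ⇐ selective methanolysis of two aryl acetates ⇐ CAN oxidative demethylation of a 5,8-diacetoxy-1,4-dimethoxynaphthalene that already carries the complete (R)-side chain; the acetate-deactivated ring cannot be oxidised, so the quinone forms on the correct ring.
- Prenyl terminus ⇐ olefin cross-metathesis of an allyl group with 2-methyl-2-butene; butyrate ⇐ lipase-catalysed, (R)-selective transesterification with vinyl butyrate, which installs the ester and raises the ee.
- C-1' stereocentre ⇐ chiral phosphoric acid-catalysed allylboration of an achiral 2-naphthaldehyde.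
- Ring differentiation ⇐ CAN oxidation of the formyl-tetramethoxynaphthalene on its formyl-free ring, then reductive acetylation; aldehyde ⇐ Vilsmeier formylation of the symmetric tetramethyl ether ⇐ a commercial dimethoxynaphthalene (bromination, Cu-methoxylation).
- Rings: none is built; the naphthalene bicycle is bought intact and only its oxidation level is adjusted (distal ring in steps 4/5, side-chain ring in step 9).

Assumptions: butylshikonin is the n-butanoate of (R)-shikonin as in the given SMILES; (R)-TRIP is taken to give the same Re-face (R) induction as with benzaldehyde, and the enantiomeric catalyst is used if the first batch shows the opposite sense; reagents written over the arrow are achiral, commercial and given with SMILES instead of numbers.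

## Route

Step 1
Reactants: 1 1,5-dimethoxynaphthalene
Product: 2 4,8-dibromo-1,5-dimethoxynaphthalene
Conditions: NBS (2.1 equiv), MeCN, rt, dark
Reagents that add atoms: N-bromosuccinimide, O=C1CCC(=O)N1Br
Why: Electrophilic aromatic bromination goes para to each methoxy group of the electron-rich naphthalene and stops at the 4,8-dibromide.

Step 2
Reactants: 2 4,8-dibromo-1,5-dimethoxynaphthalene
Product: 3 1,4,5,8-tetramethoxynaphthalene
Conditions: NaOMe (excess), CuI (20 mol%), MeOH/DMF, reflux
Reagents that add atoms: sodium methoxide, [Na+].[O-]C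
Why: Copper-catalysed Ullmann-type methoxylation replaces both aryl bromides with methoxide.

Step 3
Reactants: 3 1,4,5,8-tetramethoxynaphthalene
Product: 5 1,4,5,8-tetramethoxynaphthalene-2-carbaldehyde, via iminium chloride 4 (not isolated)
Conditions: POCl3, DMF, CHCl3, 0 °C → 65 °C; then H2O
Reagents that add atoms: N,N-dimethylformamide, CN(C)C=O; water, O
Why: Vilsmeier–Haack formylation attacks one of the four equivalent free positions and stops at the mono-aldehyde because the formyl group deactivates the product; water hydrolyses the iminium salt.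

Step 4
Reactants: 5 1,4,5,8-tetramethoxynaphthalene-2-carbaldehyde
Product: 6 6-formyl-5,8-dimethoxy-1,4-naphthoquinone (= 1,4-dimethoxy-5,8-dioxo-5,8-dihydronaphthalene-2-carbaldehyde)
Conditions: CAN (2.5 equiv), MeCN/H2O, 0 °C
Reagents that add atoms: water, O
Why: CAN oxidative demethylation of a p-dimethoxyarene takes place on the more electron-rich, formyl-free ring, which differentiates the two rings; the quinone oxygens come from water.

Step 5
Reactants: 6 6-formyl-5,8-dimethoxy-1,4-naphthoquinone
Product: 8 5,8-diacetoxy-1,4-dimethoxynaphthalene-2-carbaldehyde, via hydroquinone 7 (not isolated)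
Conditions: Na2S2O4, EtOAc/H2O, rt; then Ac2O, pyridine, DMAP (cat.), 0 °C → rt
Reagents that add atoms: acetic anhydride, CC(=O)OC(C)=O
Why: Dithionite reduces the quinone and DMAP-catalysed acetylation traps the air-sensitive hydroquinone (reductive acetylation) without touching the aldehyde; the diacetoxy ring is now inert to later CAN oxidation.

Step 6
Reactants: 8 5,8-diacetoxy-1,4-dimethoxynaphthalene-2-carbaldehyde
Product: 10 (1R)-1-(5,8-diacetoxy-1,4-dimethoxynaphthalen-2-yl)but-3-en-1-ol, via pinacol borate ester 9 (not isolated)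
Conditions: allylB(pin) (1.3 equiv), (R)-TRIP (5 mol%), toluene, −30 °C; aq. NaHCO3 work-up
Reagents that add atoms: allylboronic acid pinacol ester, C=CCB1OC(C)(C)C(C)(C)O1
Why: Chiral BINOL-phosphoric acid-catalysed allylboration proceeds through a closed chair transition state in which the (R)-catalyst directs allyl transfer to the Re face, setting the (R)-carbinol centre (about 90–96% ee expected); the aryl acetates are inert.

Step 7
Reactants: 10 (1R)-1-(5,8-diacetoxy-1,4-dimethoxynaphthalen-2-yl)but-3-en-1-ol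
Product: 11 (1R)-1-(5,8-diacetoxy-1,4-dimethoxynaphthalen-2-yl)but-3-enyl butanoate
Conditions: lipase (immobilised Burkholderia cepacia lipase, Amano PS-IM), vinyl butyrate (5 equiv), MTBE, 40 °C, stopped at ca. 95% conversion
Reagents that add atoms: vinyl butyrate, CCCC(=O)OC=C
Why: Lipase-catalysed irreversible transesterification with an enol ester follows the Kazlauskas rule (aryl large, allyl medium) and acylates the (R)-alcohol at oxygen only, so the butyrate is installed with retention while the minor enantiomer of 10 stays unacylated and is removed on silica (ee above 99%).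

Step 8
Reactants: 11 (1R)-1-(5,8-diacetoxy-1,4-dimethoxynaphthalen-2-yl)but-3-enyl butanoate
Product: 12 (1R)-1-(5,8-diacetoxy-1,4-dimethoxynaphthalen-2-yl)-4-methylpent-3-enyl butanoate
Conditions: Grubbs II (5 mol%), 2-methyl-2-butene (excess), CH2Cl2, 40 °C
Reagents that add atoms: 2-methyl-2-butene, CC=C(C)C
Why: Ruthenium-catalysed olefin cross-metathesis of the terminal alkene with excess 2-methyl-2-butene gives the trisubstituted prenyl-type alkene and volatile propene, and does not touch the stereocentre or the esters.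

Step 9
Reactants: 12 (1R)-1-(5,8-diacetoxy-1,4-dimethoxynaphthalen-2-yl)-4-methylpent-3-enyl butanoate
Product: 13 (1R)-1-(5,8-diacetoxy-1,4-dioxo-1,4-dihydronaphthalen-2-yl)-4-methylpent-3-enyl butanoate
Conditions: CAN (2.5 equiv), MeCN/H2O, 0 °C, 15 min
Reagents that add atoms: water, O
Why: CAN oxidative demethylation can only occur on the dimethoxy ring because the diacetoxy ring is deactivated, so the quinone forms on the ring bearing the side chain; short exposure at 0 °C spares the prenyl alkene and the benzylic ester.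

Step 10
Reactants: 13 (1R)-1-(5,8-diacetoxy-1,4-dioxo-1,4-dihydronaphthalen-2-yl)-4-methylpent-3-enyl butanoate
Product: 14 butylshikonin, (1R)-1-(5,8-dihydroxy-1,4-dioxo-1,4-dihydronaphthalen-2-yl)-4-methylpent-3-enyl butanoate
Conditions: NaHCO3 (solid, 4 equiv), MeOH/CH2Cl2, 0 °C → rt, N2; pH 5 buffer work-up
Reagents that add atoms: none
Why: Mild base-mediated transesterification (methanolysis) cleaves the two activated aryl acetates peri to the quinone carbonyls much faster than the secondary alkyl butyrate, releasing the naphthazarin in the tautomer drawn for the target without affecting the stereocentre.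

## Compound list

1 | 1,5-dimethoxynaphthalene | COc1cccc2c(OC)cccc12 | starting material
2 | 4,8-dibromo-1,5-dimethoxynaphthalene | COc1ccc(Br)c2c(OC)ccc(Br)c12 | intermediate
3 | 1,4,5,8-tetramethoxynaphthalene | COc1ccc(OC)c2c(OC)ccc(OC)c12 | intermediate
4 | N,N-dimethyl-1-(1,4,5,8-tetramethoxynaphthalen-2-yl)methaniminium chloride | COc1ccc(OC)c2c(OC)c(C=[N+](C)C)cc(OC)c12.[Cl-] | intermediate
5 | 1,4,5,8-tetramethoxynaphthalene-2-carbaldehyde | COc1ccc(OC)c2c(OC)c(C=O)cc(OC)c12 | intermediate
6 | 6-formyl-5,8-dimethoxy-1,4-naphthoquinone | O=Cc1cc(OC)c2C(=O)C=CC(=O)c2c1OC | intermediate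
7 | 5,8-dihydroxy-1,4-dimethoxynaphthalene-2-carbaldehyde | O=Cc1cc(OC)c2c(O)ccc(O)c2c1OC | intermediate
8 | 5,8-diacetoxy-1,4-dimethoxynaphthalene-2-carbaldehyde | O=Cc1cc(OC)c2c(OC(C)=O)ccc(OC(C)=O)c2c1OC | intermediate
9 | 2-{[(1R)-1-(5,8-diacetoxy-1,4-dimethoxynaphthalen-2-yl)but-3-enyl]oxy}-4,4,5,5-tetramethyl-1,3,2-dioxaborolane | CC1(C)OB(O[C@H](CC=C)c2cc(OC)c3c(OC(C)=O)ccc(OC(C)=O)c3c2OC)OC1(C)C | intermediate
10 | (1R)-1-(5,8-diacetoxy-1,4-dimethoxynaphthalen-2-yl)but-3-en-1-ol | O[C@H](CC=C)c1cc(OC)c2c(OC(C)=O)ccc(OC(C)=O)c2c1OC | intermediate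
11 | (1R)-1-(5,8-diacetoxy-1,4-dimethoxynaphthalen-2-yl)but-3-enyl butanoate | CCCC(=O)O[C@H](CC=C)c1cc(OC)c2c(OC(C)=O)ccc(OC(C)=O)c2c1OC | intermediate
12 | (1R)-1-(5,8-diacetoxy-1,4-dimethoxynaphthalen-2-yl)-4-methylpent-3-enyl butanoate | CCCC(=O)O[C@H](CC=C(C)C)c1cc(OC)c2c(OC(C)=O)ccc(OC(C)=O)c2c1OC | intermediate
13 | (1R)-1-(5,8-diacetoxy-1,4-dioxo-1,4-dihydronaphthalen-2-yl)-4-methylpent-3-enyl butanoate | CCCC(=O)O[C@H](CC=C(C)C)C1=CC(=O)c2c(OC(C)=O)ccc(OC(C)=O)c2C1=O | intermediate
14 | butylshikonin, (1R)-1-(5,8-dihydroxy-1,4-dioxo-1,4-dihydronaphthalen-2-yl)-4-methylpent-3-enyl butanoate | CCCC(=O)O[C@H](CC=C(C)C)C1=CC(=O)c2c(O)ccc(O)c2C1=O | target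

## Totals and risks

Total step count: 10. Longest linear sequence: 10 steps (fully linear, 1 → 14).

The three steps most likely to fail are steps 6, 7 and 10.

**Step 6 (enantioselectivity or conversion of the allylboration on the ortho-methoxy aldehyde).** The fallback sets out from 8 and replaces asymmetric C–C bond formation by catalytic asymmetric ketone reduction. Barbier allylation (allyl bromide, Zn, THF/sat. aq. NH4Cl, 0 °C) gives racemic 1-(5,8-diacetoxy-1,4-dimethoxynaphthalen-2-yl)but-3-en-1-ol F1. Dess–Martin oxidation (NaHCO3-buffered, CH2Cl2) gives the β,γ-unsaturated ketone 1-(5,8-diacetoxy-1,4-dimethoxynaphthalen-2-yl)but-3-en-1-one F2, which is used at once to avoid isomerisation into conjugation. Corey–Bakshi–Shibata reduction ((S)-Me-CBS 20 mol%, catecholborane, toluene, −78 °C; aryl as the large group) gives 2-{[(1R)-1-(5,8-diacetoxy-1,4-dimethoxynaphthalen-2-yl)but-3-enyl]oxy}-1,3,2-benzodioxaborole F3, hydrolysed on work-up. The route is rejoined at 10, and the lipase step still removes residual (S)-alcohol.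

**Step 7 (the lipase may transfer acetyl from the aryl acetates of 10 to the alcohol, or be slow on this substrate).** The fallback sets out from 5 and runs the enzymatic step before any aryl ester is present. The same (R)-TRIP allylboration gives 4,4,5,5-tetramethyl-2-{[(1R)-1-(1,4,5,8-tetramethoxynaphthalen-2-yl)but-3-enyl]oxy}-1,3,2-dioxaborolane F4, hydrolysed on work-up to (1R)-1-(1,4,5,8-tetramethoxynaphthalen-2-yl)but-3-en-1-ol F5. The same lipase with vinyl butyrate gives (1R)-1-(1,4,5,8-tetramethoxynaphthalen-2-yl)but-3-enyl butanoate F6. CAN (MeCN/H2O, 0 °C) should oxidise mainly the unsubstituted ring, because the 1-acyloxyalkyl group shields and deactivates its own ring, giving (1R)-1-(1,4-dimethoxy-5,8-dioxo-5,8-dihydronaphthalen-2-yl)but-3-enyl butanoate F7. Na2S2O4 then gives (1R)-1-(5,8-dihydroxy-1,4-dimethoxynaphthalen-2-yl)but-3-enyl butanoate F8, which Ac2O/pyridine/DMAP acetylates without isolation. The route is rejoined at 11.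

**Step 10 (partial loss of the butyrate, or base damage to the quinone, during selective deacetylation).** The fallback sets out from 13 and gives up selectivity. Saponification of all three esters (1 M NaOH, MeOH/H2O, 0 °C → rt, N2, then acidification) gives (R)-shikonin, 5,8-dihydroxy-2-[(1R)-1-hydroxy-4-methylpent-3-enyl]naphthalene-1,4-dione F9. Steglich esterification (butanoic acid, DCC, DMAP cat., CH2Cl2, 0 °C) then acylates only the side-chain hydroxyl, because the peri-chelated phenols are unreactive. The route is rejoined at 14.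

## Further compounds

F1 | step 6 | racemic 1-(5,8-diacetoxy-1,4-dimethoxynaphthalen-2-yl)but-3-en-1-ol | OC(CC=C)c1cc(OC)c2c(OC(C)=O)ccc(OC(C)=O)c2c1OC
F2 | step 6 | 1-(5,8-diacetoxy-1,4-dimethoxynaphthalen-2-yl)but-3-en-1-one | O=C(CC=C)c1cc(OC)c2c(OC(C)=O)ccc(OC(C)=O)c2c1OC
F3 | step 6 | 2-{[(1R)-1-(5,8-diacetoxy-1,4-dimethoxynaphthalen-2-yl)but-3-enyl]oxy}-1,3,2-benzodioxaborole | B1(O[C@H](CC=C)c2cc(OC)c3c(OC(C)=O)ccc(OC(C)=O)c3c2OC)Oc4ccccc4O1
F4 | step 7 | 4,4,5,5-tetramethyl-2-{[(1R)-1-(1,4,5,8-tetramethoxynaphthalen-2-yl)but-3-enyl]oxy}-1,3,2-dioxaborolane | CC1(C)OB(O[C@H](CC=C)c2cc(OC)c3c(OC)ccc(OC)c3c2OC)OC1(C)C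
F5 | step 7 | (1R)-1-(1,4,5,8-tetramethoxynaphthalen-2-yl)but-3-en-1-ol | O[C@H](CC=C)c1cc(OC)c2c(OC)ccc(OC)c2c1OC
F6 | step 7 | (1R)-1-(1,4,5,8-tetramethoxynaphthalen-2-yl)but-3-enyl butanoate | CCCC(=O)O[C@H](CC=C)c1cc(OC)c2c(OC)ccc(OC)c2c1OC
F7 | step 7 | (1R)-1-(1,4-dimethoxy-5,8-dioxo-5,8-dihydronaphthalen-2-yl)but-3-enyl butanoate | CCCC(=O)O[C@H](CC=C)c1cc(OC)c2C(=O)C=CC(=O)c2c1OC
F8 | step 7 | (1R)-1-(5,8-dihydroxy-1,4-dimethoxynaphthalen-2-yl)but-3-enyl butanoate | CCCC(=O)O[C@H](CC=C)c1cc(OC)c2c(O)ccc(O)c2c1OC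
F9 | step 10 | (R)-shikonin, 5,8-dihydroxy-2-[(1R)-1-hydroxy-4-methylpent-3-enyl]naphthalene-1,4-dione | O[C@H](CC=C(C)C)C1=CC(=O)c2c(O)ccc(O)c2C1=O
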